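The bicyclic core is disconnected at C5–C6 in ring B (C1–C8–C7–C6–C5–C9). Since C5 bears only a methyl group that a bridgehead anion can receive at the end, ring A (C1–C2–C3–C4–C5–C9) can start as an achiral 2,6-dimethoxycyclohexa-2,5-diene with enantiotopic enol ethers, whose C1 carries prenyl and the C8 gem-dimethyl carbon bearing a diazomethyl ketone. A single copper–bis(oxazoline) carbene transfer bonds C6 to C5 and, temporarily, to C9; acid then cuts the donor–acceptor C6–C9 bond, leaving ring B closed, C9 as bridging ketone and both bridgeheads set. The precursor is reached by forming the congested C1–C8 bond on the arene before Birch reduction.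

Key step: step 7

Remarks on the chemistry
- Locants C1–C9 are those of the bicyclo[3.3.1]nonane, with C1 the prenyl-bearing bridgehead next to C8 (CMe2); they are used for all intermediates, including the monocyclic ones.
- The target is (1R,5R,7R), with the C7 prenyl group endo, on the face of ring B that carries the C2–C3–C4 bridge. Precursor 15 is achiral. Product 17, (1S,5S) by the CIP rules, has the same spatial arrangement at C1 and C5 as 29; the descriptors differ only through priority changes at C2 and C4. No correction of connectivity or configuration was needed.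
- C7 is carried through Birch reduction and C1 alkylation as a secondary alkoxide and is turned into the diazo ketone by diazo transfer on a methyl ketone. A free, very hindered carboxylic acid next to two acid-labile enol ethers, and its activation, are thereby avoided.
- Assumption: the (S,S)-ligand is taken to select the enol ether that leads to 17; if a trial run gives the antipode, the (R,R)-ligand is used.
- The bis(enol ethers) 8, 11, 12 and 15 are acid-labile; work-ups are kept neutral to basic and chromatography is done on Et3N-deactivated silica.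

Step 1
Reactants: 1 2-bromo-1,3-dimethoxybenzene; 2 methyl 2-methylpropanoate (methyl isobutyrate)
Product: 4 methyl 2-(2,6-dimethoxyphenyl)-2-methylpropanoate, via lithium ester enolate 3 (not isolated)
Conditions: Cy2NH, n-BuLi, toluene, 0 °C; 2, rt; then 1, Pd(dba)2 (2 mol %), P(t-Bu)3 (2 mol %), rt → 50 °C
Reagents that add atoms: none
Why: Palladium-catalysed α-arylation of an ester enolate (Buchwald–Hartwig type) should forge the aryl–C8 bond through oxidative addition, transmetalation with the lithium enolate and reductive elimination, the bulky P(t-Bu)3 ligand being what tolerates an ortho,ortho-disubstituted bromide and a quaternary α-carbon.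

Step 2
Reactants: 4 methyl 2-(2,6-dimethoxyphenyl)-2-methylpropanoate
Product: 6 3-(2,6-dimethoxyphenyl)-3-methylbutan-2-one, via silyl ketone enolate 5 (not isolated)
Conditions: Me3SiCH2Li (2.5 equiv), pentane–THF, 0 °C → rt; then MeOH, rt
Reagents that add atoms: (trimethylsilyl)methyllithium, [Li]C[Si](C)(C)C
Why: Addition of Me3SiCH2Li to the ester gives an α-silyl ketone that is deprotonated at once to an enolate inert to a second addition, and methanolysis then removes silicon, a known one-flask ester-to-methyl-ketone conversion that suits hindered esters.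

Step 3
Reactants: 6 3-(2,6-dimethoxyphenyl)-3-methylbutan-2-one
Product: 8 racemic 3-(2,6-dimethoxycyclohexa-2,5-dien-1-yl)-3-methylbutan-2-ol, via aryl alkoxide 7 (not isolated)
Conditions: Li, NH3(l), THF, t-BuOH, −78 → −33 °C; solid NH4Cl
Reagents that add atoms: none
Why: In this Birch reduction the isolated ketone should be reduced first to its alkoxide, after which the 2-alkyl-1,3-dimethoxyarene takes up hydrogen at C1 (ipso) and C4 (para), so that both methoxy groups stay on sp2 carbons; the carbinol centre is racemic and is erased in step 5.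

Step 4
Reactants: 8 racemic 3-(2,6-dimethoxycyclohexa-2,5-dien-1-yl)-3-methylbutan-2-ol; 9 1-bromo-3-methylbut-2-ene (prenyl bromide)
Product: 11 racemic 3-[2,6-dimethoxy-1-(3-methylbut-2-en-1-yl)cyclohexa-2,5-dien-1-yl]-3-methylbutan-2-ol, via dilithiated dienyl alkoxide 10 (not isolated)
Conditions: t-BuLi (2.2 equiv), THF, −78 °C; then DMPU, 9, −78 → 0 °C
Reagents that add atoms: none
Why: After the alkoxide has consumed one equivalent of base, lithiation of the doubly allylic C1–H between the two methoxyvinyl groups and SN2 alkylation of the cyclohexadienyl anion at its central carbon (as in the stepwise alkylation of 1,5-dimethoxycyclohexa-1,4-dienes) should make C1 quaternary, with only a primary allylic halide having to approach because the C1–C8 bond already exists.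

Step 5
Reactants: 11 racemic 3-[2,6-dimethoxy-1-(3-methylbut-2-en-1-yl)cyclohexa-2,5-dien-1-yl]-3-methylbutan-2-ol
Product: 12 3-[2,6-dimethoxy-1-(3-methylbut-2-en-1-yl)cyclohexa-2,5-dien-1-yl]-3-methylbutan-2-one
Conditions: Dess–Martin periodinane, pyridine, CH2Cl2, 0 °C → rt
Reagents that add atoms: none
Why: Dess–Martin oxidation handles hindered secondary alcohols, and pyridine buffering should spare the acid-labile enol ethers and the prenyl alkene.

Step 6
Reactants: 12 3-[2,6-dimethoxy-1-(3-methylbut-2-en-1-yl)cyclohexa-2,5-dien-1-yl]-3-methylbutan-2-one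
Product: 15 1-diazo-3-[2,6-dimethoxy-1-(3-methylbut-2-en-1-yl)cyclohexa-2,5-dien-1-yl]-3-methylbutan-2-one (achiral, C1 prochiral), via lithium enolate 13 (not isolated), via trifluoroacetyl diketone 14 (not isolated)
Conditions: LiN(SiMe3)2, THF, −78 °C; CF3CO2CH2CF3; then MsN3, Et3N, H2O (1 equiv), MeCN, rt
Reagents that add atoms: methanesulfonyl azide, CS(=O)(=O)N=[N+]=[N-]
Why: In this detrifluoroacetylative (Danheiser) diazo transfer the methyl group is the only enolisable position, its enolate is trifluoroacetylated, and the activated 1,3-diketone should accept the diazo group from MsN3 with loss of the trifluoroacetyl group under conditions free of acid and of diazomethane.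

Step 7
Reactants: 15 1-diazo-3-[2,6-dimethoxy-1-(3-methylbut-2-en-1-yl)cyclohexa-2,5-dien-1-yl]-3-methylbutan-2-one
Product: 17 (1S,5S)-2-methoxy-8,8-dimethyl-1-(3-methylbut-2-en-1-yl)bicyclo[3.3.1]non-2-ene-7,9-dione (C5 bridgehead still C–H), via methoxycyclopropyl ketone 16 (not isolated)
Conditions: (CuOTf)2·C6H6 (5 mol %), (S,S)-t-Bu-box [2,2′-(propane-2,2-diyl)bis((4S)-4-tert-butyl-4,5-dihydrooxazole)] (12 mol %), toluene, rt → 50 °C, slow addition of 15; then PPTS (0.2 equiv), acetone–H2O (10:1), rt
Reagents that add atoms: water, O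
Why: Monovalent copper bound to the C2-symmetric bis(oxazoline) should decompose the diazo ketone to an electrophilic copper carbene at C6, which adds across the enol ether C9=C5 to give the donor–acceptor cyclopropane 16; PPTS then triggers push–pull heterolysis of C6–C9 (methoxy donor on C9, ketone acceptor on C7), the oxocarbenium ion being hydrolysed to the C9 ketone and the C6 enol protonated. The closest known reaction type is the copper–bis(oxazoline) asymmetric intramolecular cyclopropanation of α-diazo ketones tethered to methoxycyclohexadienes, followed by acid opening of the methoxycyclopropyl ketone. Closure follows the 1-diazohex-5-en-2-one mode, a five-membered ring through C6–C9 fused to the cyclopropane (bicyclo[3.1.0]hexanone), and ring B (C1–C8–C7–C6–C5–C9) is the six-membered ring closed through C5–C6 that remains once C6–C9 is cut. C1 becomes stereogenic because the ligand steers the carbene to one of the two enantiotopic enol ethers, and C5 follows from it because the tether reaches only the ring face on which C8 sits, so both bridgeheads are fixed in one event. The step needs enantiotopic-group selection (ligand control), chemoselection for the enol ether, which is more electron-rich and one atom closer than the prenyl alkene, and regioselective cyclopropane cleavage, secured by the donor and acceptor sitting on C9 and C6; the gem-dimethyl group at C8 aids cyclisation (Thorpe–Ingold effect) and offers no α-hydrogen for migration. The strained donor–acceptor cyclopropane should ionise far faster than the remaining C2 enol ether is protonated, so that group and the prenyl chain survive the acid stage.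

Step 8
Reactants: 17 (1S,5S)-2-methoxy-8,8-dimethyl-1-(3-methylbut-2-en-1-yl)bicyclo[3.3.1]non-2-ene-7,9-dione
Product: 18 (1S,5S)-2-methoxy-8,8-dimethyl-7-methylidene-1-(3-methylbut-2-en-1-yl)bicyclo[3.3.1]non-2-en-9-one
Conditions: Cp2TiMe2 (2.5 equiv), toluene, 65 °C, dark
Reagents that add atoms: dimethyltitanocene, [CH3-].[CH3-].[Ti+4].c1cc[cH-]c1.c1cc[cH-]c1
Why: In this Petasis methylenation the thermally formed titanium methylidene should engage the C7 ketone, which has a CH2 flank, in preference to the C9 ketone buried between two bridgeheads, and the non-basic reagent leaves the enolisable ketone and the enol ether intact.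

Step 9
Reactants: 18 (1S,5S)-2-methoxy-8,8-dimethyl-7-methylidene-1-(3-methylbut-2-en-1-yl)bicyclo[3.3.1]non-2-en-9-one; 19 1-bromo-2-methylprop-1-ene
Product: 21 (1S,5R,7R)-2-methoxy-8,8-dimethyl-1,7-bis(3-methylbut-2-en-1-yl)bicyclo[3.3.1]non-2-en-9-one (C7 prenyl endo), via B-alkyl-9-BBN borane 20 (not isolated)
Conditions: 9-BBN, THF, 0 °C → rt; then 19, Pd(dppf)Cl2 (5 mol %), AsPh3, K3PO4 (aq), DMF, 50 °C
Reagents that add atoms: none
Why: 9-BBN should add only to the 1,1-disubstituted alkene, boron to CH2 and hydrogen to C7 from the convex exo face (anti to the C2–C3–C4 bridge), so the CH2 group ends endo as in the target, and B-alkyl Suzuki–Miyaura coupling with the vinyl bromide completes the prenyl chain.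

Step 10
Reactants: 21 (1S,5R,7R)-2-methoxy-8,8-dimethyl-1,7-bis(3-methylbut-2-en-1-yl)bicyclo[3.3.1]non-2-en-9-one
Product: 23 (1S,5R,7R)-2-methoxy-8,8-dimethyl-1,7-bis(3-methylbut-2-en-1-yl)bicyclo[3.3.1]non-2-ene-4,9-dione, via allylic tert-butyl peroxide 22 (not isolated)
Conditions: t-BuOOH (5 equiv, in decane), Pd(OH)2/C (10 mol %), K2CO3, CH2Cl2, 0 °C → rt
Reagents that add atoms: tert-butyl hydroperoxide, CC(C)(C)OO
Why: In this peroxide-based allylic oxidation the tert-butylperoxyl radical should abstract the weakest C–H, the C4 methylene allylic to the electron-rich enol ether, and the allylic peroxide collapses to the ketone to give the vinylogous ester.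

Step 11
Reactants: 23 (1S,5R,7R)-2-methoxy-8,8-dimethyl-1,7-bis(3-methylbut-2-en-1-yl)bicyclo[3.3.1]non-2-ene-4,9-dione
Product: 25 (1S,5R,7R)-2-methoxy-5,8,8-trimethyl-1,7-bis(3-methylbut-2-en-1-yl)bicyclo[3.3.1]non-2-ene-4,9-dione, via bridgehead lithium compound 24 (not isolated)
Conditions: LiN(i-Pr)2 (commercial solution, 1.3 equiv), THF, −78 °C; then MeI, −78 → 0 °C
Reagents that add atoms: iodomethane, CI
Why: Bridgehead lithiation–alkylation should remove C5–H, acidified by the flanking C4 and C9 carbonyls, and methylate the pyramidal anion with retention, the only geometry the bicycle allows.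

Step 12
Reactants: 25 (1S,5R,7R)-2-methoxy-5,8,8-trimethyl-1,7-bis(3-methylbut-2-en-1-yl)bicyclo[3.3.1]non-2-ene-4,9-dione; 26 2-methylpropanoyl chloride (isobutyryl chloride)
Product: 28 (1S,5S,7R)-2-methoxy-5,8,8-trimethyl-1,7-bis(3-methylbut-2-en-1-yl)-3-(2-methylpropanoyl)bicyclo[3.3.1]non-2-ene-4,9-dione, via vinyllithium 27 (not isolated)
Conditions: lithium 2,2,6,6-tetramethylpiperidide (from the amine and n-BuLi, 3 equiv), THF, −78 °C; then 26, −78 → −40 °C
Reagents that add atoms: none
Why: With both bridgeheads blocked, the hindered amide should deprotonate the vinylic C3–H of the β-methoxy enone, and acylation of the vinyllithium by the acid chloride at low temperature is a known way to install the C3 acyl group of such bicyclic vinylogous esters.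

Step 13
Reactants: 28 (1S,5S,7R)-2-methoxy-5,8,8-trimethyl-1,7-bis(3-methylbut-2-en-1-yl)-3-(2-methylpropanoyl)bicyclo[3.3.1]non-2-ene-4,9-dione
Product: 29 (1R,5R,7R)-4-hydroxy-5,8,8-trimethyl-1,7-bis(3-methylbut-2-en-1-yl)-3-(2-methylpropanoyl)bicyclo[3.3.1]non-3-ene-2,9-dione (CNP0265287.1)
Conditions: LiCl (10 equiv), DMSO, 120 °C; dilute aqueous HCl work-up
Reagents that add atoms: none
Why: Chloride should cleave the vinylogous methyl ester by SN2 attack at the O-methyl carbon (Krapcho-type demethylation) without touching the prenyl groups or the stereocentres, and acidification gives the enolised β-triketone, which equilibrates to the tautomer drawn.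

Compound list
1 | 2-bromo-1,3-dimethoxybenzene | COc1cccc(OC)c1Br | starting material
2 | methyl 2-methylpropanoate (methyl isobutyrate) | COC(=O)C(C)C | starting material
3 | lithium 1-methoxy-2-methylprop-1-en-1-olate (formed in situ) | [Li+].COC([O-])=C(C)C | intermediate
4 | methyl 2-(2,6-dimethoxyphenyl)-2-methylpropanoate | COC(=O)C(C)(C)c1c(OC)cccc1OC | intermediate
5 | lithium enolate of 3-(2,6-dimethoxyphenyl)-3-methyl-1-(trimethylsilyl)butan-2-one (formed in situ) | [Li+].[O-]C(=C[Si](C)(C)C)C(C)(C)c1c(OC)cccc1OC | intermediate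
6 | 3-(2,6-dimethoxyphenyl)-3-methylbutan-2-one | CC(=O)C(C)(C)c1c(OC)cccc1OC | intermediate
7 | lithium 3-(2,6-dimethoxyphenyl)-3-methylbutan-2-olate, racemic (formed in situ) | [Li+].CC([O-])C(C)(C)c1c(OC)cccc1OC | intermediate
8 | 3-(2,6-dimethoxycyclohexa-2,5-dien-1-yl)-3-methylbutan-2-ol, racemic | CC(O)C(C)(C)C1C(OC)=CCC=C1OC | intermediate
9 | 1-bromo-3-methylbut-2-ene (prenyl bromide) | CC(C)=CCBr | starting material
10 | dilithium salt of 8: C7 alkoxide and C1 cyclohexadienyl anion (formed in situ) | [Li+].[Li+].CC([O-])C(C)(C)[C-]1C(OC)=CCC=C1OC | intermediate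
11 | 3-[2,6-dimethoxy-1-(3-methylbut-2-en-1-yl)cyclohexa-2,5-dien-1-yl]-3-methylbutan-2-ol, racemic | CC(O)C(C)(C)C1(CC=C(C)C)C(OC)=CCC=C1OC | intermediate
12 | 3-[2,6-dimethoxy-1-(3-methylbut-2-en-1-yl)cyclohexa-2,5-dien-1-yl]-3-methylbutan-2-one | CC(=O)C(C)(C)C1(CC=C(C)C)C(OC)=CCC=C1OC | intermediate
13 | lithium enolate of 12 at the methyl group (formed in situ) | [Li+].C=C([O-])C(C)(C)C1(CC=C(C)C)C(OC)=CCC=C1OC | intermediate
14 | 1,1,1-trifluoro-5-[2,6-dimethoxy-1-(3-methylbut-2-en-1-yl)cyclohexa-2,5-dien-1-yl]-5-methylhexane-2,4-dione (formed in situ) | O=C(CC(=O)C(F)(F)F)C(C)(C)C1(CC=C(C)C)C(OC)=CCC=C1OC | intermediate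
15 | 1-diazo-3-[2,6-dimethoxy-1-(3-methylbut-2-en-1-yl)cyclohexa-2,5-dien-1-yl]-3-methylbutan-2-one | COC1=CCC=C(OC)C1(CC=C(C)C)C(C)(C)C(=O)C=[N+]=[N-] | intermediate
16 | 6,9-dimethoxy-4,4-dimethyl-5-(3-methylbut-2-en-1-yl)tricyclo[3.3.1.0(2,9)]non-6-en-3-one; in the route locants the cyclopropane is C5–C6–C9, fused on the face of ring A that carries C8, with C1 and C5 as in 17 (formed in situ) | CC(C)=CC[C@@]12C(OC)=CC[C@H]3[C@@H](C(=O)C1(C)C)[C@@]23OC | intermediate
17 | (1S,5S)-2-methoxy-8,8-dimethyl-1-(3-methylbut-2-en-1-yl)bicyclo[3.3.1]non-2-ene-7,9-dione | O=C1C[C@H]2C(=O)[C@](CC=C(C)C)(C(OC)=CC2)C1(C)C | intermediate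
18 | (1S,5S)-2-methoxy-8,8-dimethyl-7-methylidene-1-(3-methylbut-2-en-1-yl)bicyclo[3.3.1]non-2-en-9-one | C=C1C[C@H]2C(=O)[C@](CC=C(C)C)(C(OC)=CC2)C1(C)C | intermediate
19 | 1-bromo-2-methylprop-1-ene | CC(C)=CBr | starting material
20 | 9-{[(1S,5R,7R)-2-methoxy-8,8-dimethyl-1-(3-methylbut-2-en-1-yl)-9-oxobicyclo[3.3.1]non-2-en-7-yl]methyl}-9-borabicyclo[3.3.1]nonane, CH2B endo (formed in situ) | B1(C[C@@H]3C[C@H]4C(=O)[C@](CC=C(C)C)(C(OC)=CC4)C3(C)C)C2CCCC1CCC2 | intermediate
21 | (1S,5R,7R)-2-methoxy-8,8-dimethyl-1,7-bis(3-methylbut-2-en-1-yl)bicyclo[3.3.1]non-2-en-9-one, C7 prenyl endo | CC(C)=CC[C@@H]1C[C@H]2C(=O)[C@](CC=C(C)C)(C(OC)=CC2)C1(C)C | intermediate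
22 | 4-(tert-butylperoxy) derivative of 21, C4 epimers (formed in situ) | CC(C)=CC[C@@H]1C[C@H]2C(=O)[C@](CC=C(C)C)(C(OC)=CC2OOC(C)(C)C)C1(C)C | intermediate
23 | (1S,5R,7R)-2-methoxy-8,8-dimethyl-1,7-bis(3-methylbut-2-en-1-yl)bicyclo[3.3.1]non-2-ene-4,9-dione | CC(C)=CC[C@@H]1C[C@H]2C(=O)[C@](CC=C(C)C)(C(OC)=CC2=O)C1(C)C | intermediate
24 | C5-lithio derivative of 23 (formed in situ) | CC(C)=CC[C@@H]1C[C@@]2([Li])C(=O)[C@](CC=C(C)C)(C(OC)=CC2=O)C1(C)C | intermediate
25 | (1S,5R,7R)-2-methoxy-5,8,8-trimethyl-1,7-bis(3-methylbut-2-en-1-yl)bicyclo[3.3.1]non-2-ene-4,9-dione | CC(C)=CC[C@@H]1C[C@@]2(C)C(=O)[C@](CC=C(C)C)(C(OC)=CC2=O)C1(C)C | intermediate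
26 | 2-methylpropanoyl chloride (isobutyryl chloride) | CC(C)C(Cl)=O | starting material
27 | C3-lithio derivative of 25 (formed in situ) | CC(C)=CC[C@@H]1C[C@@]2(C)C(=O)[C@](CC=C(C)C)(C(OC)=C([Li])C2=O)C1(C)C | intermediate
28 | (1S,5S,7R)-2-methoxy-5,8,8-trimethyl-1,7-bis(3-methylbut-2-en-1-yl)-3-(2-methylpropanoyl)bicyclo[3.3.1]non-2-ene-4,9-dione | CC(C)=CC[C@@H]1C[C@@]2(C)C(=O)[C@](CC=C(C)C)(C(OC)=C(C(=O)C(C)C)C2=O)C1(C)C | intermediate
29 | (1R,5R,7R)-4-hydroxy-5,8,8-trimethyl-1,7-bis(3-methylbut-2-en-1-yl)-3-(2-methylpropanoyl)bicyclo[3.3.1]non-3-ene-2,9-dione | CC(C)=CC[C@@H]1C[C@@]2(C)C(=O)[C@](CC=C(C)C)(C(=O)C(C(=O)C(C)C)=C2O)C1(C)C | target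

Total step count: 13. Longest linear sequence: 13 steps (1 and 2 to 29).

Steps most likely to fail

Step 7. What may go wrong: an acceptor-only carbene may discriminate the two enantiotopic enol ethers poorly, or be diverted into carbene dimerisation, Wolff rearrangement or attack on the prenyl alkene, because the fully substituted tether slows its approach to C5. The fallback switches to an acceptor/acceptor carbene, for which copper–bis(oxazoline) cyclopropanation is best established. It sets out from 12: the lithium enolate (LiN(SiMe3)2) is sulfonylated with PhSO2F to give 1-(benzenesulfonyl)-3-[2,6-dimethoxy-1-(3-methylbut-2-en-1-yl)cyclohexa-2,5-dien-1-yl]-3-methylbutan-2-one F1. Ordinary diazo transfer (4-acetamidobenzenesulfonyl azide, Et3N, MeCN) gives the α-diazo-β-keto sulfone F2. CuOTf/bis(oxazoline) cyclopropanation gives the C6-sulfonyl cyclopropane F3, which PPTS in wet acetone opens to the C6-sulfonyl dione F4. SmI2 in THF–MeOH at −78 °C removes the sulfonyl group, and the route is rejoined at 17.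

Step 4. What may go wrong: incomplete lithiation of the crowded C1–H, or alkylation of the dienyl anion at its terminal carbons (C3, C5) or through the tertiary end of the prenyl unit (SN2′), giving regioisomers. The fallback makes C1 quaternary while C8 is still a methylene and adds the two methyl groups afterwards. It sets out from 1 (with 9 as before): bromine–lithium exchange (n-BuLi) and opening of methyloxirane with BF3·OEt2 give 1-(2,6-dimethoxyphenyl)propan-2-ol F5. Birch reduction gives 1-(2,6-dimethoxycyclohexa-2,5-dien-1-yl)propan-2-ol F6, and t-BuLi then 9 gives the C1-prenylated alcohol F7. Dess–Martin oxidation gives 1-[2,6-dimethoxy-1-(3-methylbut-2-en-1-yl)cyclohexa-2,5-dien-1-yl]propan-2-one F8. Diazo transfer as in step 6 (kinetic enolate at the methyl group, trifluoroacetyl diketone F9) gives the diazo ketone F10. CuOTf/bis(oxazoline) cyclopropanation gives the cyclopropyl ketone lacking the C8 methyl groups F11. Two rounds of LiN(i-Pr)2/MeI at C8, the only enolisable position, pass through the monomethyl ketone F12 and deliver 16, which is opened to 17 under the acid stage of step 7. This detour also bypasses steps 1 and 2.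

Step 10. What may go wrong: hydrogen abstraction at the allylic CH2 and CH3 groups of the two prenyl chains, or over-oxidation, competing with abstraction at C4. The fallback carries out the C4 oxidation before the second prenyl chain exists, so that only the C1 prenyl group, whose CH2 sits on a quaternary carbon, can compete. It sets out from 17: the same t-BuOOH/Pd(OH)2/C oxidation gives (1S,5R)-2-methoxy-8,8-dimethyl-1-(3-methylbut-2-en-1-yl)bicyclo[3.3.1]non-2-ene-4,7,9-trione F13. Cp2TiMe2 methylenates the C7 ketone, the vinylogous ester and the shielded C9 ketone being less reactive, to give the 7-methylidene-4,9-dione F14. 9-BBN hydroboration from the exo face (B-alkyl-9-BBN borane F15) and Suzuki–Miyaura coupling with 19 rejoin the route at 23.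

Further compounds
F1 | step 7 | 1-(benzenesulfonyl)-3-[2,6-dimethoxy-1-(3-methylbut-2-en-1-yl)cyclohexa-2,5-dien-1-yl]-3-methylbutan-2-one | O=C(CS(=O)(=O)c1ccccc1)C(C)(C)C1(CC=C(C)C)C(OC)=CCC=C1OC
F2 | step 7 | 1-(benzenesulfonyl)-1-diazo-3-[2,6-dimethoxy-1-(3-methylbut-2-en-1-yl)cyclohexa-2,5-dien-1-yl]-3-methylbutan-2-one | O=C(C(=[N+]=[N-])S(=O)(=O)c1ccccc1)C(C)(C)C1(CC=C(C)C)C(OC)=CCC=C1OC
F3 | step 7 | C6-benzenesulfonyl analogue of cyclopropane 16 | CC(C)=CC[C@@]12C(OC)=CC[C@H]3[C@](C(=O)C1(C)C)(S(=O)(=O)c4ccccc4)[C@@]23OC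
F4 | step 7 | C6-benzenesulfonyl analogue of 17, C6 epimers | O=C1C(S(=O)(=O)c3ccccc3)[C@H]2C(=O)[C@](CC=C(C)C)(C(OC)=CC2)C1(C)C
F5 | step 4 | 1-(2,6-dimethoxyphenyl)propan-2-ol, racemic | CC(O)Cc1c(OC)cccc1OC
F6 | step 4 | 1-(2,6-dimethoxycyclohexa-2,5-dien-1-yl)propan-2-ol, racemic | CC(O)CC1C(OC)=CCC=C1OC
F7 | step 4 | 1-[2,6-dimethoxy-1-(3-methylbut-2-en-1-yl)cyclohexa-2,5-dien-1-yl]propan-2-ol, racemic | CC(O)CC1(CC=C(C)C)C(OC)=CCC=C1OC
F8 | step 4 | 1-[2,6-dimethoxy-1-(3-methylbut-2-en-1-yl)cyclohexa-2,5-dien-1-yl]propan-2-one | CC(=O)CC1(CC=C(C)C)C(OC)=CCC=C1OC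
F9 | step 4 | 1,1,1-trifluoro-5-[2,6-dimethoxy-1-(3-methylbut-2-en-1-yl)cyclohexa-2,5-dien-1-yl]pentane-2,4-dione | O=C(CC(=O)C(F)(F)F)CC1(CC=C(C)C)C(OC)=CCC=C1OC
F10 | step 4 | 1-diazo-3-[2,6-dimethoxy-1-(3-methylbut-2-en-1-yl)cyclohexa-2,5-dien-1-yl]propan-2-one | [N-]=[N+]=CC(=O)CC1(CC=C(C)C)C(OC)=CCC=C1OC
F11 | step 4 | analogue of cyclopropane 16 lacking both C8 methyl groups | CC(C)=CC[C@@]12C(OC)=CC[C@H]3[C@@H](C(=O)C1)[C@@]23OC
F12 | step 4 | analogue of cyclopropane 16 with one C8 methyl group, C8 epimers | CC(C)=CC[C@@]12C(OC)=CC[C@H]3[C@@H](C(=O)C1C)[C@@]23OC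
F13 | step 10 | (1S,5R)-2-methoxy-8,8-dimethyl-1-(3-methylbut-2-en-1-yl)bicyclo[3.3.1]non-2-ene-4,7,9-trione | O=C1C[C@H]2C(=O)[C@](CC=C(C)C)(C(OC)=CC2=O)C1(C)C
F14 | step 10 | (1S,5R)-2-methoxy-8,8-dimethyl-7-methylidene-1-(3-methylbut-2-en-1-yl)bicyclo[3.3.1]non-2-ene-4,9-dione | C=C1C[C@H]2C(=O)[C@](CC=C(C)C)(C(OC)=CC2=O)C1(C)C
F15 | step 10 | B-alkyl-9-BBN borane from F14, CH2B endo at C7 | B1(C[C@@H]3C[C@H]4C(=O)[C@](CC=C(C)C)(C(OC)=CC4=O)C3(C)C)C2CCCC1CCC2
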